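**Strategy.** The cyclohexane ring is built by a formal [3+3] annulation. The ring C=O carbon and the C(OH)CH3 carbon sit 1,4 across the ring (a homoaldol relationship), and the ring CH next to the gem-dimethyl carbon is the β-carbon of an α-methyl enal that linalool supplies. A silylium-catalysed cascade joins a siloxycyclopropane (the CH2–CH2–C(O)CH3 unit) to that enal: ring-opening aldol addition makes the CH2–C(carbinol) bond, and the liberated silyl-activated ketone closes the ring by a type 2 carbonyl–ene reaction onto the olefinic CH, which sets both ring stereocenters. The ring ketone is carried as a silyl ether stereocenter, the gem-dimethyl carbon as an exocyclic methylene; oxidation and reductive methylation finish.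

Key step: step 6

Remark: the sense of induction of the chiral acid in step 6 is not known for this substrate class; the (S,S) acid is written, and the enantiomer that gives the (5S) silyl ether 10 is the one to be used.

Step 1
Reactants: 1 (R)-(−)-linalool
Product: 3 (3R)-3,7-dimethyloct-6-ene-1,3-diol, via alkylborane 2 (not isolated)
Conditions: 9-BBN (2.2 equiv), THF, 0 °C → rt; then NaOH, H2O2, 0 °C → rt
Reagents that add atoms: hydrogen peroxide OO
Why: Hydroboration–oxidation: 9-BBN should add in the anti-Markovnikov sense to the monosubstituted vinyl group much faster than to the trisubstituted alkene, and the tertiary carbinol stereocenter is not touched.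

Step 2
Reactants: 3 (3R)-3,7-dimethyloct-6-ene-1,3-diol; 4 umbelliferone (7-hydroxy-2H-chromen-2-one)
Product: 5 7-{[(3R)-3-hydroxy-3,7-dimethyloct-6-en-1-yl]oxy}-2H-chromen-2-one
Conditions: PPh3, DIAD, THF, 0 °C → rt
Reagents that add atoms: none
Why: Mitsunobu etherification: only the primary hydroxyl is activated as the oxyphosphonium ion and displaced by the acidic phenol, while the hindered tertiary alcohol and its stereocenter stay untouched.

Step 3
Reactants: 5 7-{[(3R)-3-hydroxy-3,7-dimethyloct-6-en-1-yl]oxy}-2H-chromen-2-one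
Product: 6 (2E,6R)-6-hydroxy-2,6-dimethyl-8-[(2-oxo-2H-chromen-7-yl)oxy]oct-2-enal
Conditions: SeO2 (1.2 equiv), 1,4-dioxane, 80 °C
Reagents that add atoms: selenium dioxide O=[Se]=O
Why: Riley allylic oxidation: ene reaction and [2,3]-sigmatropic shift should oxidise the (E)-methyl group of the trisubstituted alkene selectively, and the excess of SeO2 carries the allylic alcohol on to the (E)-enal.

Step 4
Reactants: 6 (2E,6R)-6-hydroxy-2,6-dimethyl-8-[(2-oxo-2H-chromen-7-yl)oxy]oct-2-enal
Product: 7 (2E,6R)-2,6-dimethyl-8-[(2-oxo-2H-chromen-7-yl)oxy]-6-[(trimethylsilyl)oxy]oct-2-enal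
Conditions: TMSCl, imidazole, DMF, 0 °C → rt
Reagents that add atoms: chlorotrimethylsilane C[Si](C)(C)Cl
Why: O-silylation of the tertiary alcohol masks the only protic and nucleophilic group before the acid-catalysed cascade.

Step 5
Reactants: 8 1-methylcyclopropan-1-ol
Product: 9 trimethyl[(1-methylcyclopropyl)oxy]silane
Conditions: TMSCl, imidazole, CH2Cl2, 0 °C → rt
Reagents that add atoms: chlorotrimethylsilane C[Si](C)(C)Cl
Why: O-silylation gives the homo-enol silyl ether that serves as donor of the CH2–CH2–C(O)CH3 unit.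

Step 6
Reactants: 7 (2E,6R)-2,6-dimethyl-8-[(2-oxo-2H-chromen-7-yl)oxy]-6-[(trimethylsilyl)oxy]oct-2-enal; 9 trimethyl[(1-methylcyclopropyl)oxy]silane
Product: 12 7-{[(3R)-5-[(1R,2S,5S)-2,5-dihydroxy-2-methyl-6-methylidenecyclohexyl]-3-hydroxy-3-methylpentyl]oxy}-2H-chromen-2-one, via keto silyl ether 10 (not isolated), via cyclised silyl ether 11 (not isolated)
Conditions: 9 (2 equiv), IDPi acid HN[P(=NSO2CF3)(O2L)]2 (5 mol %; O2L = (S)-3,3′-bis[3,5-bis(trifluoromethyl)phenyl]-1,1′-binaphthalene-2,2′-diolate), toluene, −78 → −40 °C; then K2CO3, MeOH, 0 °C → rt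
Reagents that add atoms: none
Why: Proposed new method: the silylated chiral acid passes its silyl cation to the aldehyde oxygen of 7, and the strained C(O)–CH2 σ bond of 9 then attacks the activated carbonyl carbon as a homo-enol silyl ether, which forms the bond between the former aldehyde carbon and the CH2 terminus and leaves the methyl ketone of 10 as its O-silyl oxocarbenium ion pair. The closest known reaction types are the Lewis-acid homoaldol of siloxycyclopropanes with aldehydes, the Mukaiyama aldol–Prins cascade and the alkylaluminium-halide-promoted type 2 carbonyl–ene cyclisation of methyl ketones; new is the use of a simple ketone-derived siloxycyclopropane under silylium counter-anion catalysis and the direct hand-over of the oxocarbenium ion to the ene step. In that step the olefinic CH adds to the ketone carbon while a hydrogen of the vinylic methyl group moves to oxygen through a chair-like six-centre array, so the six-membered carbocycle closes in the type 2 ene mode (tether on the central carbon of the ene unit) and the double bond becomes exocyclic in 11. The silyl ether stereocenter is set in the first event by the chiral counter-anion; the two ring stereocenters follow from it in the second, because the (E)-alkene holds the side chain equatorial, the hydrogen transfer forces the new C–O bond axial and thus cis to the side chain with the methyl group equatorial, and the silyloxy group stays pseudo-axial to avoid 1,2-allylic strain with the vinylic methyl group, which leaves one chair. The step needs 1,2- and not 1,4-attack on the enal and ene closure faster than desilylation, oxygen participation or cation capture; the α-methyl and β-alkyl substituents of the enal, the low temperature and the non-nucleophilic confined anion are relied on for this.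

Step 7
Reactants: 12 7-{[(3R)-5-[(1R,2S,5S)-2,5-dihydroxy-2-methyl-6-methylidenecyclohexyl]-3-hydroxy-3-methylpentyl]oxy}-2H-chromen-2-one
Product: 13 7-{[(3R)-3-hydroxy-5-[(1R,2S)-2-hydroxy-2-methyl-6-methylidene-5-oxocyclohexyl]-3-methylpentyl]oxy}-2H-chromen-2-one
Conditions: Dess–Martin periodinane, CH2Cl2, 0 °C
Reagents that add atoms: none
Why: Dess–Martin oxidation: only the secondary allylic alcohol can be oxidised, which removes the relay stereocenter and should give the α-methylene ketone (used at once), the two tertiary alcohols being inert.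

Step 8
Reactants: 13 7-{[(3R)-3-hydroxy-5-[(1R,2S)-2-hydroxy-2-methyl-6-methylidene-5-oxocyclohexyl]-3-methylpentyl]oxy}-2H-chromen-2-one
Product: 15 7-{[(3R)-3-hydroxy-5-[(1R,6S)-6-hydroxy-2,2,6-trimethyl-3-oxocyclohexyl]-3-methylpentyl]oxy}-2H-chromen-2-one, via lithium enolate 14 (not isolated)
Conditions: LiBH(s-Bu)3 (1.05 equiv), THF, −78 °C; then MeI, DMPU, −78 → 0 °C
Reagents that add atoms: iodomethane CI
Why: Reductive alkylation of an enone: conjugate hydride addition to the unhindered exocyclic methylene carbon should give the enolate regiospecifically at the future quaternary carbon, which iodomethane methylates to the gem-dimethyl group without touching a stereocenter.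

**Compound list**

1 | (R)-(−)-linalool, (3R)-3,7-dimethylocta-1,6-dien-3-ol | CC(C)=CCC[C@@](C)(O)C=C | starting material
2 | 9-[(3S)-3-hydroxy-3,7-dimethyloct-6-en-1-yl]-9-borabicyclo[3.3.1]nonane | CC(C)=CCC[C@@](C)(O)CCB1C2CCCC1CCC2 | intermediate
3 | (3R)-3,7-dimethyloct-6-ene-1,3-diol | CC(C)=CCC[C@@](C)(O)CCO | intermediate
4 | umbelliferone, 7-hydroxy-2H-chromen-2-one | Oc1ccc2ccc(=O)oc2c1 | starting material
5 | 7-{[(3R)-3-hydroxy-3,7-dimethyloct-6-en-1-yl]oxy}-2H-chromen-2-one | CC(C)=CCC[C@@](C)(O)CCOc1ccc2ccc(=O)oc2c1 | intermediate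
6 | (2E,6R)-6-hydroxy-2,6-dimethyl-8-[(2-oxo-2H-chromen-7-yl)oxy]oct-2-enal | O=C/C(C)=C/CC[C@@](C)(O)CCOc1ccc2ccc(=O)oc2c1 | intermediate
7 | (2E,6R)-2,6-dimethyl-8-[(2-oxo-2H-chromen-7-yl)oxy]-6-[(trimethylsilyl)oxy]oct-2-enal | O=C/C(C)=C/CC[C@@](C)(O[Si](C)(C)C)CCOc1ccc2ccc(=O)oc2c1 | intermediate
8 | 1-methylcyclopropan-1-ol | CC1(O)CC1 | starting material
9 | trimethyl[(1-methylcyclopropyl)oxy]silane | CC1(O[Si](C)(C)C)CC1 | intermediate
10 | (5S,6E,10R)-6,10-dimethyl-12-[(2-oxo-2H-chromen-7-yl)oxy]-5,10-bis[(trimethylsilyl)oxy]dodec-6-en-2-one (formed as its O-silyl oxocarbenium ion pair) | CC(=O)CC[C@H](O[Si](C)(C)C)/C(C)=C/CC[C@@](C)(O[Si](C)(C)C)CCOc1ccc2ccc(=O)oc2c1 | intermediate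
11 | 7-{[(3R)-5-[(1R,2S,5S)-2-hydroxy-2-methyl-6-methylidene-5-[(trimethylsilyl)oxy]cyclohexyl]-3-methyl-3-[(trimethylsilyl)oxy]pentyl]oxy}-2H-chromen-2-one | C=C1[C@@H](O[Si](C)(C)C)CC[C@](C)(O)[C@@H]1CC[C@@](C)(O[Si](C)(C)C)CCOc1ccc2ccc(=O)oc2c1 | intermediate
12 | 7-{[(3R)-5-[(1R,2S,5S)-2,5-dihydroxy-2-methyl-6-methylidenecyclohexyl]-3-hydroxy-3-methylpentyl]oxy}-2H-chromen-2-one (ring hydroxyl at the methyl-bearing carbon cis to the side chain, allylic hydroxyl trans to it) | C=C1[C@@H](O)CC[C@](C)(O)[C@@H]1CC[C@@](C)(O)CCOc1ccc2ccc(=O)oc2c1 | intermediate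
13 | 7-{[(3R)-3-hydroxy-5-[(1R,2S)-2-hydroxy-2-methyl-6-methylidene-5-oxocyclohexyl]-3-methylpentyl]oxy}-2H-chromen-2-one | C=C1C(=O)CC[C@](C)(O)[C@@H]1CC[C@@](C)(O)CCOc1ccc2ccc(=O)oc2c1 | intermediate
14 | lithium (3R,4S)-4-hydroxy-3-{(3R)-3-hydroxy-3-methyl-5-[(2-oxo-2H-chromen-7-yl)oxy]pentyl}-2,4-dimethylcyclohex-1-en-1-olate | [Li+].CC1=C([O-])CC[C@](C)(O)[C@@H]1CC[C@@](C)(O)CCOc1ccc2ccc(=O)oc2c1 | intermediate
15 | 7-{[(3R)-3-hydroxy-5-[(1R,6S)-6-hydroxy-2,2,6-trimethyl-3-oxocyclohexyl]-3-methylpentyl]oxy}-2H-chromen-2-one (CNP0414652.1) | CC1(C)C(=O)CC[C@](C)(O)[C@@H]1CC[C@@](C)(O)CCOc1ccc2ccc(=O)oc2c1 | target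

**Step count.** Total: 8 steps. Longest linear sequence: 7 steps (1, 2, 3, 4, 6, 7, 8); step 5 is a one-step side branch.

**Steps most likely to fail**

Step 6. The cyclopropane σ bond may be too weak a nucleophile for the silylated enal. Conjugate attack, participation of the silyloxy oxygen at the activated ketone, capture of the tertiary cation by the side-chain silyl ether, or poor induction by the counter-anion may also erode the cascade. The fallback uses known chemistry, sets out from 7 and returns at 12. Titanium-mediated enantioselective addition of (CH2=CHCH2CH2)2Zn to the aldehyde of 7 should give the dienol F1. Conditions are Ti(OiPr)4 and catalytic N,N′-cyclohexane-1,2-diylbis(trifluoromethanesulfonamide), using the ligand enantiomer that delivers the (8S) alcohol. Silylation with TBSCl and imidazole gives the tert-butyldimethylsilyl ether F2. Wacker–Tsuji oxidation of the terminal vinyl group (PdCl2, CuCl, O2, DMF–H2O) gives the methyl ketone F3. Me2AlCl (CH2Cl2, −78 → 0 °C) then effects the type 2 carbonyl–ene closure to the cyclised silyl ether F4 through the same chair. HF·pyridine removes both silyl groups to give 12.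

Step 8. The borohydride may attack the coumarin lactone, or the enolate may equilibrate by proton transfer before it is methylated, which would scramble the site of alkylation. The fallback sets out from 13 and returns at 15. RhCl(PPh3)3-catalysed 1,4-hydrosilylation with Et3SiH gives the regiodefined triethylsilyl enol ether F5. Benzyltrimethylammonium fluoride and MeI in THF then release and methylate the enolate under conditions that do not touch the lactone.

Step 3. Oxidation may stop at the allylic alcohol or run on to the acid, and the free tertiary hydroxyl may close onto the enal by oxa-Michael addition at 80 °C. The fallback sets out from 5 and returns at 6. Cross-metathesis of the isopropylidene group of 5 with methacrolein (second-generation Hoveyda–Grubbs catalyst, CH2Cl2, 40 °C) gives the (E)-enal directly, without an oxidant.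

Further compounds
F1 | step 6 | 7-{[(3R,6E,8S)-8-hydroxy-3,7-dimethyl-3-[(trimethylsilyl)oxy]dodeca-6,11-dien-1-yl]oxy}-2H-chromen-2-one | C=CCC[C@H](O)/C(C)=C/CC[C@@](C)(O[Si](C)(C)C)CCOc1ccc2ccc(=O)oc2c1
F2 | step 6 | 7-{[(3R,6E,8S)-8-[(tert-butyldimethylsilyl)oxy]-3,7-dimethyl-3-[(trimethylsilyl)oxy]dodeca-6,11-dien-1-yl]oxy}-2H-chromen-2-one | C=CCC[C@H](O[Si](C)(C)C(C)(C)C)/C(C)=C/CC[C@@](C)(O[Si](C)(C)C)CCOc1ccc2ccc(=O)oc2c1
F3 | step 6 | (5S,6E,10R)-5-[(tert-butyldimethylsilyl)oxy]-6,10-dimethyl-12-[(2-oxo-2H-chromen-7-yl)oxy]-10-[(trimethylsilyl)oxy]dodec-6-en-2-one | CC(=O)CC[C@H](O[Si](C)(C)C(C)(C)C)/C(C)=C/CC[C@@](C)(O[Si](C)(C)C)CCOc1ccc2ccc(=O)oc2c1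
F4 | step 6 | 7-{[(3R)-5-[(1R,2S,5S)-5-[(tert-butyldimethylsilyl)oxy]-2-hydroxy-2-methyl-6-methylidenecyclohexyl]-3-methyl-3-[(trimethylsilyl)oxy]pentyl]oxy}-2H-chromen-2-one | C=C1[C@@H](O[Si](C)(C)C(C)(C)C)CC[C@](C)(O)[C@@H]1CC[C@@](C)(O[Si](C)(C)C)CCOc1ccc2ccc(=O)oc2c1
F5 | step 8 | 7-{[(3R)-3-hydroxy-5-[(1R,6S)-6-hydroxy-2,6-dimethyl-3-[(triethylsilyl)oxy]cyclohex-2-en-1-yl]-3-methylpentyl]oxy}-2H-chromen-2-one | CC1=C(O[Si](CC)(CC)CC)CC[C@](C)(O)[C@@H]1CC[C@@](C)(O)CCOc1ccc2ccc(=O)oc2c1
F0 | step 3 | none | none
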